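An average chain length is one division: monomer in chains over chains begun. The earlier runs show the top of that fraction, and the bottom has to be guessed.

| setting | larch | elm | flask |
|---|---|---|---|
| Z | 0.40 M | 0.40 M | 0.40 M |
| X | 10 mM | 40 mM | 20 mM |
| remark | run made earlier | run made earlier |  |
| time |  |  | 6.0 min |

- larch (time / min: D / %, Z / %): 0.500: 29.8, 70.5; 0.833: 42.1, 58.6; 1.33: 51.6, 48.8; 2.00: 57.5, 42.3; 3.00: 60.9, 39.6; 5.00: 61.5, 38.0; 8.00: 61.7, 38.5
- elm (time / min: D / %, Z / %): 0.417: 54.4, 46.0; 1.00: 60.7, 38.7; 2.00: 61.7, 39.0; 3.00: 61.1, 38.9; 4.00: 61.6, 38.5; 6.00: 62.2, 38.2; 8.00: 61.4, 38.7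

(standard deviation of a reading: 0.3 percentage points)

1. whether the average number of monomer units in a chain (chains begun, living or dead) reaches 10 by 6.0 min (no / yes)
2. average number of monomer units in a chain (chains begun, living or dead) at 6.0 min

- the average divides the monomer in chains by the number of chains begun, living and dead together
- the earlier runs do not show the number of chains; that part of a forecast is a guess

Does [D] stop? Larch and elm both level off with D near 61.5% of the Z charged, although elm held 4.00 times the X of larch.

Does the flask get there in time? In larch, the gap between D and that level has a half-time of 0.506 min, read at 1.33 min. The same reading in elm gives a rate 3.77 times that of larch, so the rate roughly follows the charge of X. My reckoning for the flask is then a half-time of 0.253 min, and 6.0 min is far longer, so on this reckoning the flask stands at the level by then.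

How long are the chains there? If each X begins one chain, the length is 12.3: the plateau length, defined as [D] at the level over the [X] charged. That is more than the 10 wanted, which on the same count of one chain per X needs D at half of the Z charged.

The forecast says yes and 12.3, taking “each X starts one chain” and noting that the chain count is not measured.

The flask gives yes and 12.9, and the average passes 10 at 0.558 min.

    D + J → Z + J, rate k1*[J] as long as [D] is above zero (k = 0.386 s⁻¹)
    Z + X → J + D (k = 0.607 L mol⁻¹ s⁻¹)
    X → G (k = 0.0114 s⁻¹)
    Z + J → D + J, rate k4*[J]*[Z] (k = 2.50 L mol⁻¹ s⁻¹)

In the flask, X at the start goes into J 21 times faster than into G, a selectivity factor for beginning chains. At 6.00 min X stands at 0%, [J] at 0.0190 M and [G] at 9.76 × 10⁻⁴ M, and the flask's 12.9 lies above the plateau length by a factor of 1.05, while [X] charged over [J] is 1.05.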